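The six-membered ring is cut at C1–C6 and C2–C3, which leads back to isoprene and a 2-acyloxyacrolein. The feature used is the remote origin of chirality at carbinol carbon C1 of the cyclohexane. Its two ring arms differ only at C4 and C5, so no neighbouring centre could induce it. A single catalyst-controlled, para-selective [4+2] cycloaddition closes this ring, puts the alkene at C4=C5, and fixes C1 with its oxygen and the carbon destined to be C1' of the cyclopentane. The precursor is 2-(benzoyloxy)prop-2-enal, a 1,1-disubstituted dienophile. Later the C1 hydroxyl passes its configuration on to C4 and C5 via a bromoether, and an auxiliary-controlled [2+2] annulation builds the five-membered ring.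

Key step: step 3

Labels: cyclohexane C1 (carbinol), C2, C3, C4 (Me, Cl), C5 (Br), C6. Cyclopentane C1' (quaternary, bound to C1), C2' (CMe2), C3' (CHBr), C4', C5'. O7 is the bridge oxygen of the bicyclic intermediates.

Assumption: the sense of induction of the catalyst in step 3 and of the pyrrolidine auxiliary in step 9 is taken from the working models given in the Why lines; both are available as either antipode, so a reversed sense would be met with the mirror-image catalyst or auxiliary and no other change.

Step 1
Reactants: 1 2,2-dimethyl-1,3-dioxan-5-one; 2 benzoyl chloride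
Product: 4 2,2-dimethyl-4H-1,3-dioxin-5-yl benzoate, via potassium enolate 3 (not isolated)
Conditions: KN(SiMe3)2, THF, −78 °C; then 2, −78 → 0 °C
Reagents that add atoms: none
Why: O-acylation of a ketone enolate: the dissociated potassium enolate reacts with the hard acid chloride at oxygen, giving the enol ester that is also the 4H-1,3-dioxin needed for step 2; no stereocenter is formed.

Step 2
Reactants: 4 2,2-dimethyl-4H-1,3-dioxin-5-yl benzoate
Product: 5 2-(benzoyloxy)prop-2-enal
Conditions: toluene, 110 °C, BHT (trace), acetone distilled off; used at once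
Reagents that add atoms: none
Why: Retro-hetero-Diels–Alder reaction: the 4H-1,3-dioxin cycloreverts thermally into acetone and the oxadiene, i.e. the 2-acyloxyacrolein, and removal of the volatile ketone makes the cleavage irreversible.

Step 3
Reactants: 5 2-(benzoyloxy)prop-2-enal; 6 isoprene (2-methylbuta-1,3-diene)
Product: 7 (1R)-1-formyl-4-methylcyclohex-3-en-1-yl benzoate
Conditions: (R)-1,1'-binaphthyl-2,2'-diamine (10 mol %), Tf2NH (19 mol %), EtCN, −40 °C, 6 in excess
Reagents that add atoms: none
Why: The primary ammonium salt condenses reversibly with the formyl group of 5 to an iminium ion, whose lowered LUMO reacts with s-cis 6 in a concerted but asynchronous [4π+2π] cycloaddition in which C2–C3 forms ahead of C1–C6; hydrolysis of the adduct iminium returns the catalyst. The closest known reaction type is the catalytic enantioselective Diels–Alder reaction of 2-acyloxy- and 2-haloacroleins with simple dienes under chiral ammonium or oxazaborolidinium catalysis. The cyclohexene ring (C1–C6) closes by suprafacial union of both diene termini with the two alkene carbons of the dienophile, i.e. an intermolecular six-membered [4+2] closure. C1, the only new stereocenter, is set by the catalyst, whose binaphthyl wall covers the Si face of the acyloxy-bearing carbon so that the diene adds to its Re face and the 1R adduct results. The further selectivity needed is para orientation, which frontier-orbital matching secures: the isoprene terminus attached to the methyl-substituted carbon has the largest HOMO lobe and pairs with the unsubstituted CH2 of the iminium ion, the site of its largest LUMO lobe. Endo or exo approach is immaterial, since both lead to the same single stereocenter.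

Step 4
Reactants: 7 (1R)-1-formyl-4-methylcyclohex-3-en-1-yl benzoate
Product: 8 (1R)-1-(1-hydroxyethyl)-4-methylcyclohex-3-en-1-ol (both epimers at the new carbinol carbon)
Conditions: MeMgBr (4 equiv), THF, −78 °C → rt; aqueous work-up
Reagents that add atoms: methylmagnesium bromide, C[Mg]Br
Why: Grignard addition: one equivalent adds to the aldehyde and two consume the benzoate (directly or after its 1,2-shift to the new alkoxide), so methylation and deprotection happen in one flask; the new carbinol carbon forms unselectively, which is harmless because step 5 flattens it, and C1 is not touched.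

Step 5
Reactants: 8 (1R)-1-(1-hydroxyethyl)-4-methylcyclohex-3-en-1-ol
Product: 9 1-[(1R)-1-hydroxy-4-methylcyclohex-3-en-1-yl]ethan-1-one
Conditions: IBX (2-iodoxybenzoic acid), DMSO, rt
Reagents that add atoms: none
Why: IBX oxidation: the secondary hydroxyl of a 1,2-diol is taken to the α-ketol without glycol cleavage, while the tertiary hydroxyl and the trisubstituted alkene are inert.

Step 6
Reactants: 9 1-[(1R)-1-hydroxy-4-methylcyclohex-3-en-1-yl]ethan-1-one
Product: 10 1-[(1R,3S,4S)-3-bromo-4-methyl-7-oxabicyclo[2.2.1]heptan-1-yl]ethan-1-one (bromine endo)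
Conditions: NBS, CH2Cl2, 0 °C, dark
Reagents that add atoms: N-bromosuccinimide, O=C1CCC(=O)N1Br
Why: Intramolecular bromoetherification (5-exo, Markovnikov): bromonium formation is reversible and only the ion on the face opposite to the C1 hydroxyl can be opened by it, through a boat conformer, at tertiary C4, so the tether sets C4–O7 cis to C1–O and anti addition sets C5–Br endo; alkene and hydroxyl are masked in one operation.

Step 7
Reactants: 10 1-[(1R,3S,4S)-3-bromo-4-methyl-7-oxabicyclo[2.2.1]heptan-1-yl]ethan-1-one
Product: 11 (1S,2S,4R)-2-bromo-1-methyl-4-(prop-1-en-2-yl)-7-oxabicyclo[2.2.1]heptane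
Conditions: MePPh3Br, KOtBu, THF, 0 °C → rt
Reagents that add atoms: methylenetriphenylphosphorane, C=P(c1ccccc1)(c1ccccc1)c1ccccc1
Why: Wittig methylenation of a methyl ketone with the non-stabilised ylide; the bridgehead α-carbon cannot epimerise and the endo bromide has no antiperiplanar hydrogen for E2 loss of HBr.

Step 8
Reactants: 12 2-methylpropanoyl chloride; 13 (2R,5R)-2,5-dimethylpyrrolidine
Product: 14 1-[(2R,5R)-2,5-dimethylpyrrolidin-1-yl]-2-methylpropan-1-one
Conditions: aq NaOH, CH2Cl2, 0 °C
Reagents that add atoms: none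
Why: Schotten–Baumann N-acylation of the secondary amine; its two stereocenters are not involved.

Step 9
Reactants: 11 (1S,2S,4R)-2-bromo-1-methyl-4-(prop-1-en-2-yl)-7-oxabicyclo[2.2.1]heptane; 14 1-[(2R,5R)-2,5-dimethylpyrrolidin-1-yl]-2-methylpropan-1-one
Product: 17 (3R)-3-[(1R,3S,4S)-3-bromo-4-methyl-7-oxabicyclo[2.2.1]heptan-1-yl]-2,2,3-trimethylcyclobutan-1-one, via keteniminium triflate 15 (not isolated), via cyclobutaniminium triflate 16 (not isolated)
Conditions: Tf2O, 2,4,6-collidine, ClCH2CH2Cl, −15 → 80 °C; then aq NaHCO3, reflux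
Reagents that add atoms: water, O
Why: Keteniminium–alkene [2+2] cycloaddition with a chiral pyrrolidine amide: the CH2 terminus of 11 attacks the central carbon of 15 and the tertiary cationic character developing at C1' is quenched by the CMe2 carbon, which fixes the regiochemistry (C1' next to CMe2); the bicycle hardly differentiates the two alkene faces, so C1' is set by the C2-symmetric auxiliary, closure being expected with the bulky bicycle on the ring face opposite to the methyl of the pyrrolidine carbon that lies next to CMe2 and buttresses it; the tied-back bridgehead keeps the alkene accessible and the bridged ether cannot undergo the semipinacol shift open to a free or silylated allylic carbinol.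

Step 10
Reactants: 17 (3R)-3-[(1R,3S,4S)-3-bromo-4-methyl-7-oxabicyclo[2.2.1]heptan-1-yl]-2,2,3-trimethylcyclobutan-1-one
Product: 18 (3R)-3-[(1R,3S,4S)-3-bromo-4-methyl-7-oxabicyclo[2.2.1]heptan-1-yl]-2,2,3-trimethylcyclopentan-1-one
Conditions: CH2N2, Et2O–MeOH, 0 °C → rt
Reagents that add atoms: diazomethane, C=[N+]=[N-]
Why: Diazomethane ring expansion (Büchner–Curtius–Schlotterbeck type) driven by release of cyclobutanone strain: in the betaine the less substituted CH2 (C5') migrates in preference to CMe2, so the inserted carbon becomes C4' and the carbonyl stays at C3' beside the gem-dimethyl carbon; C1' is not involved, no Lewis acid touches the bridged ether, and the far less reactive cyclopentanone does not insert again.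

Step 11
Reactants: 18 (3R)-3-[(1R,3S,4S)-3-bromo-4-methyl-7-oxabicyclo[2.2.1]heptan-1-yl]-2,2,3-trimethylcyclopentan-1-one
Product: 19 (1R,3R)-3-[(1R,3S,4S)-3-bromo-4-methyl-7-oxabicyclo[2.2.1]heptan-1-yl]-2,2,3-trimethylcyclopentan-1-ol
Conditions: (S)-2-methyl-CBS-oxazaborolidine (20 mol %), BH3·SMe2, THF, −20 °C; MeOH, then H2O
Reagents that add atoms: none
Why: Corey–Bakshi–Shibata reduction: the catalyst tells the quaternary C2' flank (large) from the C4'H2 flank (small), as it does for other 2,2-disubstituted cyclopentanones, so the (S)-catalyst gives the 3'R carbinol (OH cis to the C1' methyl, trans to the bicycle) under reagent control whatever the modest bias of the ring.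

Step 12
Reactants: 19 (1R,3R)-3-[(1R,3S,4S)-3-bromo-4-methyl-7-oxabicyclo[2.2.1]heptan-1-yl]-2,2,3-trimethylcyclopentan-1-ol
Product: 20 (1S,2S,4R)-2-bromo-4-[(1R,3S)-3-bromo-1,2,2-trimethylcyclopentyl]-1-methyl-7-oxabicyclo[2.2.1]heptane
Conditions: CBr4, PPh3, toluene, 0 → 80 °C
Reagents that add atoms: carbon tetrabromide, BrC(Br)(Br)Br
Why: Appel reaction: bromide displaces the alkoxyphosphonium group in an SN2 process with inversion, turning 3'R-OH into 3'S-Br (cis to the bicycle); five-membered rings accept backside attack more readily than six-membered ones, secondary carbinols beside a gem-dimethyl group have been brominated in this way in bromoterpene chemistry, and the tertiary hydroxyl is still masked.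

Step 13
Reactants: 20 (1S,2S,4R)-2-bromo-4-[(1R,3S)-3-bromo-1,2,2-trimethylcyclopentyl]-1-methyl-7-oxabicyclo[2.2.1]heptane
Product: 22 (1R,3S,4S)-3-bromo-1-[(1R,3S)-3-bromo-1,2,2-trimethylcyclopentyl]-4-chloro-4-methylcyclohexan-1-ol, via trichlorotitanium alkoxide 21 (not isolated)
Conditions: TiCl4 (1.2 equiv), CH2Cl2–hexane, −78 °C; then ice-water
Reagents that add atoms: titanium tetrachloride, Cl[Ti](Cl)(Cl)Cl
Why: Proposed new method: TiCl4 binds O7; the endo C5–Br bond lies antiperiplanar to C4–O7, so heterolysis of that bond is assisted by bromine and gives a bromonium ion on the face opposite to the departing oxygen (the reverse of step 6), which a chloride of the titanate still held on the C1 oxygen opens at tertiary C4 from the oxygen face; two inversions mean net retention at C4 (Cl cis to C1–OH, trans to Br), while C1, C5, C1' and C3' are untouched; the closest known reaction types are the Lewis-acid opening of 7-oxabicyclo[2.2.1]heptanes to halocyclohexanols and substitution of bromohydrin derivatives with retention through neighbouring bromine; what is new is that the assisted C4–O7 cleavage must outrun the unassisted C1–O7 cleavage.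

Compound list
1 | 2,2-dimethyl-1,3-dioxan-5-one | CC1(C)OCC(=O)CO1 | starting material
2 | benzoyl chloride | O=C(Cl)c1ccccc1 | starting material
3 | potassium 2,2-dimethyl-4H-1,3-dioxin-5-olate | CC1(C)OCC([O-])=CO1.[K+] | intermediate
4 | 2,2-dimethyl-4H-1,3-dioxin-5-yl benzoate | CC1(C)OCC(OC(=O)c2ccccc2)=CO1 | intermediate
5 | 2-(benzoyloxy)prop-2-enal | C=C(OC(=O)c1ccccc1)C=O | intermediate
6 | isoprene | C=CC(C)=C | starting material
7 | (1R)-1-formyl-4-methylcyclohex-3-en-1-yl benzoate | O=C[C@@]1(OC(=O)c2ccccc2)CCC(C)=CC1 | intermediate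
8 | (1R)-1-(1-hydroxyethyl)-4-methylcyclohex-3-en-1-ol, carbinol epimers | CC(O)[C@@]1(O)CCC(C)=CC1 | intermediate
9 | 1-[(1R)-1-hydroxy-4-methylcyclohex-3-en-1-yl]ethan-1-one | CC(=O)[C@@]1(O)CCC(C)=CC1 | intermediate
10 | 1-[(1R,3S,4S)-3-bromo-4-methyl-7-oxabicyclo[2.2.1]heptan-1-yl]ethan-1-one | CC(=O)[C@]12CC[C@](C)(O1)[C@@H](Br)C2 | intermediate
11 | (1S,2S,4R)-2-bromo-1-methyl-4-(prop-1-en-2-yl)-7-oxabicyclo[2.2.1]heptane | CC(=C)[C@]12CC[C@](C)(O1)[C@@H](Br)C2 | intermediate
12 | 2-methylpropanoyl chloride | CC(C)C(=O)Cl | starting material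
13 | (2R,5R)-2,5-dimethylpyrrolidine | C[C@@H]1CC[C@@H](C)N1 | starting material
14 | 1-[(2R,5R)-2,5-dimethylpyrrolidin-1-yl]-2-methylpropan-1-one | CC(C)C(=O)N1[C@H](C)CC[C@H]1C | intermediate
15 | (2R,5R)-2,5-dimethyl-1-(2-methylprop-1-en-1-ylidene)pyrrolidin-1-ium triflate | CC(C)=C=[N+]1[C@H](C)CC[C@H]1C.[O-]S(=O)(=O)C(F)(F)F | intermediate
16 | (2R,5R)-1-{(3R)-3-[(1R,3S,4S)-3-bromo-4-methyl-7-oxabicyclo[2.2.1]heptan-1-yl]-2,2,3-trimethylcyclobutylidene}-2,5-dimethylpyrrolidin-1-ium triflate | CC1(C)C(=[N+]2[C@H](C)CC[C@H]2C)C[C@@]1(C)[C@]34CC[C@](C)(O3)[C@@H](Br)C4.[O-]S(=O)(=O)C(F)(F)F | intermediate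
17 | (3R)-3-[(1R,3S,4S)-3-bromo-4-methyl-7-oxabicyclo[2.2.1]heptan-1-yl]-2,2,3-trimethylcyclobutan-1-one | CC1(C)C(=O)C[C@@]1(C)[C@]23CC[C@](C)(O2)[C@@H](Br)C3 | intermediate
18 | (3R)-3-[(1R,3S,4S)-3-bromo-4-methyl-7-oxabicyclo[2.2.1]heptan-1-yl]-2,2,3-trimethylcyclopentan-1-one | CC1(C)C(=O)CC[C@@]1(C)[C@]23CC[C@](C)(O2)[C@@H](Br)C3 | intermediate
19 | (1R,3R)-3-[(1R,3S,4S)-3-bromo-4-methyl-7-oxabicyclo[2.2.1]heptan-1-yl]-2,2,3-trimethylcyclopentan-1-ol | CC1(C)[C@H](O)CC[C@@]1(C)[C@]23CC[C@](C)(O2)[C@@H](Br)C3 | intermediate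
20 | (1S,2S,4R)-2-bromo-4-[(1R,3S)-3-bromo-1,2,2-trimethylcyclopentyl]-1-methyl-7-oxabicyclo[2.2.1]heptane | CC1(C)[C@@H](Br)CC[C@@]1(C)[C@]23CC[C@](C)(O2)[C@@H](Br)C3 | intermediate
21 | trichlorotitanium alkoxide of 22 | CC1(C)[C@@H](Br)CC[C@@]1(C)[C@@]1(O[Ti](Cl)(Cl)Cl)CC[C@](C)(Cl)[C@@H](Br)C1 | intermediate
22 | (1R,3S,4S)-3-bromo-1-[(1R,3S)-3-bromo-1,2,2-trimethylcyclopentyl]-4-chloro-4-methylcyclohexan-1-ol | CC1(C)[C@@H](Br)CC[C@@]1(C)[C@@]1(O)CC[C@](C)(Cl)[C@@H](Br)C1 | target

Total step count: 13. Longest linear sequence: 12 (steps 1–7 and 9–13; step 8 is a one-step side branch).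

Steps most likely to fail

1. Step 13 (the labelled step).
- What may go wrong: heterolysis of the other bridgehead bond, C1–O7, which no β-bromine retards, followed by chloride capture at C1, proton loss or a Wagner–Meerwein shift from C1'. The bromonium ion may also re-close to the ether.
- Fallback (known chemistry): the opening is moved forward to ketone 10. There the acetyl group on C1 rules out a C1 cation, so the known carbonyl-directed Lewis-acid opening of 7-oxanorbornanes can break only C4–O7. TiCl4 in CH2Cl2 at −78 °C, chelated by the acetyl oxygen and O7, should give the ketol 1-[(1R,3S,4S)-3-bromo-4-chloro-1-hydroxy-4-methylcyclohexyl]ethan-1-one F1, with retention at C4 through neighbouring bromine. TESOTf and 2,6-lutidine give its triethylsilyl ether F2, and Wittig methylenation gives the isopropenyl silyl ether F3. Cycloaddition with 14 under the conditions of step 9 leads through the cyclobutaniminium triflate F4 to the cyclobutanone F5. Diazomethane gives the cyclopentanone F6, CBS reduction the 3'R alcohol F7, Appel bromination the silylated dibromochloride F8, and HF·pyridine in THF releases 22. This variant is two steps longer and carries the tertiary chloride and an allylic silyl ether through the cationic cycloaddition, which is why it is held in reserve.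

2. Step 9.
- What may go wrong: poor facial selectivity at the prochiral isopropenyl carbon. Proton loss from the cationic C1' (an ene-type outcome) may also occur instead of closure between two fully substituted carbons.
- Fallback: auxiliary control is given up in favour of reagent-controlled derivatisation and separation. From 11, the smaller keteniminium ion made from N,N-dimethylisobutyramide (Tf2O, collidine) should give the N,N-dimethylcyclobutaniminium triflate F9. Hydrolysis then gives the cyclobutanone as both C1' epimers F10, and diazomethane gives the epimeric cyclopentanones F11. The (S)-CBS reduction makes both epimers 3'R, so the remote C1' epimers become cis/trans isomers of one cyclopentanol ring. Chromatography then removes the (1R,3S)-cyclopentanol F12, and the route is rejoined at 19.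

3. Step 12.
- What may go wrong: backside displacement at the neopentylic C3', on the ring face that also carries the bicycle, becomes so slow that elimination to the C3'=C4' alkene or a 1,2-methyl shift from C2' takes over. A mismatched reduction in step 11 would feed the same problem.
- Fallback: the C–Br bond is made at the sp2 stage and the stereocenter is set by hydrogen delivery. From 18, hydrazine hydrate in EtOH gives the hydrazone F13, and Barton-type bromination (NBS, pyridine) gives the vinyl bromide F14. Radical hydrogenation by hydrogen-atom transfer (Mn(dpm)3 cat., PhSiH3, tBuOOH, iPrOH) is known to preserve the C–Br bond of bromoalkenes. It generates the α-bromo radical at C3', which should take up hydrogen on the face away from the bicycle. This places bromine cis to the bicycle, and the route is rejoined at 20.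

Further compounds
F1 | step 13 | 1-[(1R,3S,4S)-3-bromo-4-chloro-1-hydroxy-4-methylcyclohexyl]ethan-1-one | CC(=O)[C@@]1(O)CC[C@](C)(Cl)[C@@H](Br)C1
F2 | step 13 | 1-[(1R,3S,4S)-3-bromo-4-chloro-4-methyl-1-(triethylsilyloxy)cyclohexyl]ethan-1-one | CC(=O)[C@@]1(O[Si](CC)(CC)CC)CC[C@](C)(Cl)[C@@H](Br)C1
F3 | step 13 | {[(1R,3S,4S)-3-bromo-4-chloro-4-methyl-1-(prop-1-en-2-yl)cyclohexyl]oxy}triethylsilane | CC(=C)[C@@]1(O[Si](CC)(CC)CC)CC[C@](C)(Cl)[C@@H](Br)C1
F4 | step 13 | (2R,5R)-1-{(3R)-3-[(1R,3S,4S)-3-bromo-4-chloro-4-methyl-1-(triethylsilyloxy)cyclohexyl]-2,2,3-trimethylcyclobutylidene}-2,5-dimethylpyrrolidin-1-ium triflate | CC1(C)C(=[N+]2[C@H](C)CC[C@H]2C)C[C@@]1(C)[C@@]1(O[Si](CC)(CC)CC)CC[C@](C)(Cl)[C@@H](Br)C1.[O-]S(=O)(=O)C(F)(F)F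
F5 | step 13 | (3R)-3-[(1R,3S,4S)-3-bromo-4-chloro-4-methyl-1-(triethylsilyloxy)cyclohexyl]-2,2,3-trimethylcyclobutan-1-one | CC1(C)C(=O)C[C@@]1(C)[C@@]1(O[Si](CC)(CC)CC)CC[C@](C)(Cl)[C@@H](Br)C1
F6 | step 13 | (3R)-3-[(1R,3S,4S)-3-bromo-4-chloro-4-methyl-1-(triethylsilyloxy)cyclohexyl]-2,2,3-trimethylcyclopentan-1-one | CC1(C)C(=O)CC[C@@]1(C)[C@@]1(O[Si](CC)(CC)CC)CC[C@](C)(Cl)[C@@H](Br)C1
F7 | step 13 | (1R,3R)-3-[(1R,3S,4S)-3-bromo-4-chloro-4-methyl-1-(triethylsilyloxy)cyclohexyl]-2,2,3-trimethylcyclopentan-1-ol | CC1(C)[C@H](O)CC[C@@]1(C)[C@@]1(O[Si](CC)(CC)CC)CC[C@](C)(Cl)[C@@H](Br)C1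
F8 | step 13 | ({(1R,3S,4S)-3-bromo-1-[(1R,3S)-3-bromo-1,2,2-trimethylcyclopentyl]-4-chloro-4-methylcyclohexyl}oxy)triethylsilane | CC1(C)[C@@H](Br)CC[C@@]1(C)[C@@]1(O[Si](CC)(CC)CC)CC[C@](C)(Cl)[C@@H](Br)C1
F9 | step 9 | N-{3-[(1R,3S,4S)-3-bromo-4-methyl-7-oxabicyclo[2.2.1]heptan-1-yl]-2,2,3-trimethylcyclobutylidene}-N-methylmethanaminium triflate, both C1' epimers | CC1(C)C(=[N+](C)C)CC1(C)[C@]23CC[C@](C)(O2)[C@@H](Br)C3.[O-]S(=O)(=O)C(F)(F)F
F10 | step 9 | 3-[(1R,3S,4S)-3-bromo-4-methyl-7-oxabicyclo[2.2.1]heptan-1-yl]-2,2,3-trimethylcyclobutan-1-one, both C1' epimers | CC1(C)C(=O)CC1(C)[C@]23CC[C@](C)(O2)[C@@H](Br)C3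
F11 | step 9 | 3-[(1R,3S,4S)-3-bromo-4-methyl-7-oxabicyclo[2.2.1]heptan-1-yl]-2,2,3-trimethylcyclopentan-1-one, both C1' epimers | CC1(C)C(=O)CCC1(C)[C@]23CC[C@](C)(O2)[C@@H](Br)C3
F12 | step 9 | (1R,3S)-3-[(1R,3S,4S)-3-bromo-4-methyl-7-oxabicyclo[2.2.1]heptan-1-yl]-2,2,3-trimethylcyclopentan-1-ol | CC1(C)[C@H](O)CC[C@]1(C)[C@]23CC[C@](C)(O2)[C@@H](Br)C3
F13 | step 12 | (3R)-3-[(1R,3S,4S)-3-bromo-4-methyl-7-oxabicyclo[2.2.1]heptan-1-yl]-2,2,3-trimethylcyclopentan-1-one hydrazone | CC1(C)C(=NN)CC[C@@]1(C)[C@]23CC[C@](C)(O2)[C@@H](Br)C3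
F14 | step 12 | (1S,2S,4R)-2-bromo-4-[(1R)-3-bromo-1,2,2-trimethylcyclopent-3-en-1-yl]-1-methyl-7-oxabicyclo[2.2.1]heptane | CC1(C)C(Br)=CC[C@@]1(C)[C@]23CC[C@](C)(O2)[C@@H](Br)C3
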